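## Retrosynthetic overview

1. The CH2CHO arm is unmasked last: alkenylboronate oxidation, after cross-metathesis of an (E)-propenyl group with vinyl-Bpin.
2. The C2–C3 bond and both stereocentres come from a deconjugative Ireland–Claisen rearrangement of a (Z)-allylic (S)-ester, with chirality transfer from (S)-but-3-yn-2-ol.
3. That ester comes from a Stille coupling of an α-iodo push-pull enal (ring fragment) with a (Z)-vinylstannane ester (acid fragment plus linker).
4. The only ring is made first: a 5-exo-dig intramolecular oxa-Michael addition of a tertiary alcohol onto a (Z)-enynal gives the 2,2-dimethyl-2,5-dihydrofuran with its exocyclic enal.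
5. Three branches converge: ring fragment (steps 1–4), acid fragment (steps 5–6), linker (steps 7–8); joined in steps 9 and 10.

Assumption: the exocyclic push-pull C=C is drawn throughout with the carbonyl group syn to ring C3, as in the target; this is taken to be the thermodynamic geometry, to which the isomers equilibrate.

## Route

Step 1
Reactants: 1 ethyl (2Z)-3-iodoprop-2-enoate; 2 methylmagnesium bromide
Product: 3 (3Z)-4-iodo-2-methylbut-3-en-2-ol
Conditions: MeMgBr (2.5 equiv), THF, −78 → 0 °C; H2O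
Reagents that add atoms: none
Why: Double Grignard addition to the ester gives the tertiary alcohol while the (Z)-vinyl iodide survives at low temperature, so the cis geometry needed for ring closure is kept.

Step 2
Reactants: 3 (3Z)-4-iodo-2-methylbut-3-en-2-ol; 4 prop-2-yn-1-ol
Product: 5 (4Z)-6-methylhept-4-en-2-yne-1,6-diol
Conditions: Pd(PPh3)2Cl2 (2 mol %), CuI (4 mol %), Et3N, THF, 25 °C
Reagents that add atoms: none
Why: Sonogashira coupling of the vinyl iodide with the terminal alkyne keeps the (Z) geometry and tolerates both free hydroxyl groups.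

Step 3
Reactants: 5 (4Z)-6-methylhept-4-en-2-yne-1,6-diol
Product: 7 (2E)-2-(5,5-dimethylfuran-2(5H)-ylidene)acetaldehyde, via ynal 6 (not isolated)
Conditions: MnO2 (15 equiv), CH2Cl2, 25 °C; filter; DBU (10 mol %), CH2Cl2, 0 → 25 °C
Reagents that add atoms: none
Why: MnO2 oxidises only the primary propargylic alcohol, and base then triggers a 5-exo-dig intramolecular oxa-Michael addition of the cis-placed tertiary hydroxyl onto the β-carbon of the ynal, closing the dihydrofuran ring with its exocyclic push-pull enal.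

Step 4
Reactants: 7 (2E)-2-(5,5-dimethylfuran-2(5H)-ylidene)acetaldehyde
Product: 8 (2Z)-2-(5,5-dimethylfuran-2(5H)-ylidene)-2-iodoacetaldehyde
Conditions: NIS (1.05 equiv), CH2Cl2, 0 °C, dark
Reagents that add atoms: N-iodosuccinimide, O=C1CCC(=O)N1I
Why: Electrophilic α-iodination at the nucleophilic enol-ether carbon of the vinylogous formate, followed by loss of the α-proton, gives the α-iodo enal for cross-coupling.

Step 5
Reactants: 9 2-(3-chloropropyl)-2-methyl-1,3-dioxolane; 10 methyl but-2-ynoate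
Product: 14 methyl (2E)-3-methyl-6-(2-methyl-1,3-dioxolan-2-yl)hex-2-enoate, via Grignard reagent 11 (not isolated), via alkylcopper 12 (not isolated), via vinylcopper adduct 13 (not isolated)
Conditions: Mg, THF, 65 °C; CuBr·SMe2 (1.0 equiv), −40 °C; 10, −78 °C; NH4Cl/H2O, −78 °C
Reagents that add atoms: none
Why: Syn carbocupration of the ynoate puts the alkyl chain trans and the methyl group cis to the ester, fixing the (E) geometry that later directs γ-deprotonation to the methyl group.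

Step 6
Reactants: 14 methyl (2E)-3-methyl-6-(2-methyl-1,3-dioxolan-2-yl)hex-2-enoate
Product: 15 (2E)-3-methyl-6-(2-methyl-1,3-dioxolan-2-yl)hex-2-enoic acid
Conditions: LiOH, THF/MeOH/H2O, 25 °C; then 1 M HCl to pH 4, 0 °C
Reagents that add atoms: lithium hydroxide, [Li+].[OH-]
Why: Ester saponification proceeds without touching the ketal or the trisubstituted alkene.

Step 7
Reactants: 16 (2S)-but-3-yn-2-ol
Product: 18 (2S)-4-(tributylstannyl)but-3-yn-2-ol, via dilithium salt 17 (not isolated)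
Conditions: n-BuLi (2.1 equiv), THF, −78 → 0 °C; Bu3SnCl (1.05 equiv), −78 → 25 °C; H2O
Reagents that add atoms: tributyltin chloride, CCCC[Sn](Cl)(CCCC)CCCC
Why: Double deprotonation and C-stannylation of the acetylide gives the alkynylstannane without touching the carbinol stereocentre.

Step 8
Reactants: 18 (2S)-4-(tributylstannyl)but-3-yn-2-ol
Product: 20 (2S,3Z)-4-(tributylstannyl)but-3-en-2-ol, via zirconium intermediate 19 (not isolated)
Conditions: Cp2Zr(H)Cl (2.2 equiv), THF, 25 °C; then H2O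
Reagents that add atoms: none
Why: Syn hydrozirconation of the stannylalkyne and protonolysis of the C–Zr bond with retention give the (Z)-vinylstannane; one equivalent of the hydride is consumed by the hydroxyl group.

Step 9
Reactants: 15 (2E)-3-methyl-6-(2-methyl-1,3-dioxolan-2-yl)hex-2-enoic acid; 20 (2S,3Z)-4-(tributylstannyl)but-3-en-2-ol
Product: 21 (2S,3Z)-4-(tributylstannyl)but-3-en-2-yl (2E)-3-methyl-6-(2-methyl-1,3-dioxolan-2-yl)hex-2-enoate
Conditions: DCC (1.1 equiv), DMAP (10 mol %), CH2Cl2, 0 °C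
Reagents that add atoms: none
Why: Steglich esterification joins the acid fragment to the linker under neutral conditions with retention at the carbinol carbon; low temperature keeps the enoate conjugated.

Step 10
Reactants: 8 (2Z)-2-(5,5-dimethylfuran-2(5H)-ylidene)-2-iodoacetaldehyde; 21 (2S,3Z)-4-(tributylstannyl)but-3-en-2-yl (2E)-3-methyl-6-(2-methyl-1,3-dioxolan-2-yl)hex-2-enoate
Product: 22 (2S,3Z,5E)-5-(5,5-dimethylfuran-2(5H)-ylidene)-6-oxohex-3-en-2-yl (2E)-3-methyl-6-(2-methyl-1,3-dioxolan-2-yl)hex-2-enoate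
Conditions: Pd2(dba)3 (5 mol %), AsPh3 (20 mol %), CuI (20 mol %), DMF, 25 °C, dark
Reagents that add atoms: none
Why: Stille coupling joins the ring fragment to the side chain with retention of both alkene geometries, and the AsPh3/CuI system runs at room temperature so the allylic ester is not ionised.

Step 11
Reactants: 22 (2S,3Z,5E)-5-(5,5-dimethylfuran-2(5H)-ylidene)-6-oxohex-3-en-2-yl (2E)-3-methyl-6-(2-methyl-1,3-dioxolan-2-yl)hex-2-enoate
Product: 25 (2R,3S,4E)-3-[(1E)-1-(5,5-dimethylfuran-2(5H)-ylidene)-2-oxoethyl]-2-[5-(2-methyl-1,3-dioxolan-2-yl)pent-1-en-2-yl]hex-4-enoic acid, via silyl ketene acetal 23 (not isolated), via trimethylsilyl ester 24 (not isolated)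
Conditions: LiN(iPr)2 (1.3 equiv), TMSCl/Et3N (premixed, 3 equiv), THF, −78 °C; then 50 °C, 6 h; H2O, pH 5 buffer
Reagents that add atoms: none
Why: Deconjugative Ireland–Claisen rearrangement: the base removes the γ-methyl proton syn to the carbonyl to give the (1Z)-silyl dienyl ketene acetal, and a chair transition state (alkenyl group of the (Z)-alkene axial, carbinol methyl equatorial) transfers the (S) carbinol chirality to C2 (R) and C3 (S), 2,3-anti, while creating the exo-methylene and the (E)-propenyl group.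

Step 12
Reactants: 25 (2R,3S,4E)-3-[(1E)-1-(5,5-dimethylfuran-2(5H)-ylidene)-2-oxoethyl]-2-[5-(2-methyl-1,3-dioxolan-2-yl)pent-1-en-2-yl]hex-4-enoic acid
Product: 26 (2R,3S,4E)-3-[(1E)-1-(5,5-dimethylfuran-2(5H)-ylidene)-2-oxoethyl]-2-(6-oxohept-1-en-2-yl)hex-4-enoic acid
Conditions: PPTS (20 mol %), acetone/H2O 9:1, 40 °C
Reagents that add atoms: water, O
Why: Mild acid-catalysed ketal hydrolysis frees the methyl ketone without epimerising C2 or opening the vinylogous ester.

Step 13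
Reactants: 26 (2R,3S,4E)-3-[(1E)-1-(5,5-dimethylfuran-2(5H)-ylidene)-2-oxoethyl]-2-(6-oxohept-1-en-2-yl)hex-4-enoic acid; 27 2-ethenyl-4,4,5,5-tetramethyl-1,3,2-dioxaborolane
Product: 28 (2R,3S,4E)-3-[(1E)-1-(5,5-dimethylfuran-2(5H)-ylidene)-2-oxoethyl]-2-(6-oxohept-1-en-2-yl)-5-(4,4,5,5-tetramethyl-1,3,2-dioxaborolan-2-yl)pent-4-enoic acid
Conditions: 27 (5 equiv), RuCl2(H2IMes)(=CH–C6H4-2-OiPr) (second-generation Hoveyda–Grubbs catalyst, 10 mol %), 1,4-benzoquinone (10 mol %), CH2Cl2, 40 °C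
Reagents that add atoms: none
Why: Olefin cross-metathesis engages only the 1,2-disubstituted propenyl group (the 1,1-disubstituted, tetrasubstituted and ring alkenes are hindered or deactivated) and swaps its methyl-bearing carbon for a boryl-bearing one with loss of propene.

Step 14
Reactants: 28 (2R,3S,4E)-3-[(1E)-1-(5,5-dimethylfuran-2(5H)-ylidene)-2-oxoethyl]-2-(6-oxohept-1-en-2-yl)-5-(4,4,5,5-tetramethyl-1,3,2-dioxaborolan-2-yl)pent-4-enoic acid
Product: 29 (2R,3S)-3-[(1E)-1-(5,5-dimethylfuran-2(5H)-ylidene)-2-oxoethyl]-5-oxo-2-(6-oxohept-1-en-2-yl)pentanoic acid (CNP0150297.1)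
Conditions: H2O2 (30 % aq.), pH 7 phosphate buffer, THF, 0 → 25 °C; then pH 3, extraction
Reagents that add atoms: hydrogen peroxide, OO
Why: Oxidation of the alkenyl C–B bond (boron-to-oxygen 1,2-migration) gives the enol, which tautomerises to the CH2CHO aldehyde under near-neutral conditions that leave both stereocentres untouched.

## Compound list

1 | ethyl (2Z)-3-iodoprop-2-enoate | CCOC(=O)/C=C\I | starting material
2 | methylmagnesium bromide | C[Mg]Br | starting material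
3 | (3Z)-4-iodo-2-methylbut-3-en-2-ol | CC(C)(O)/C=C\I | intermediate
4 | prop-2-yn-1-ol | C#CCO | starting material
5 | (4Z)-6-methylhept-4-en-2-yne-1,6-diol | OCC#C/C=C\C(C)(C)O | intermediate
6 | ynal: (4Z)-6-hydroxy-6-methylhept-4-en-2-ynal | O=CC#C/C=C\C(C)(C)O | intermediate
7 | (2E)-2-(5,5-dimethylfuran-2(5H)-ylidene)acetaldehyde | O=C/C=C1\C=CC(C)(C)O1 | intermediate
8 | (2Z)-2-(5,5-dimethylfuran-2(5H)-ylidene)-2-iodoacetaldehyde | O=C/C(I)=C1\C=CC(C)(C)O1 | intermediate
9 | 2-(3-chloropropyl)-2-methyl-1,3-dioxolane | CC1(CCCCl)OCCO1 | starting material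
10 | methyl but-2-ynoate | CC#CC(=O)OC | starting material
11 | Grignard reagent: [3-(2-methyl-1,3-dioxolan-2-yl)propyl]magnesium chloride | CC1(CCC[Mg]Cl)OCCO1 | intermediate
12 | alkylcopper: [3-(2-methyl-1,3-dioxolan-2-yl)propyl]copper | CC1(CCC[Cu])OCCO1 | intermediate
13 | vinylcopper adduct: methyl (2Z)-2-cuprio-3-methyl-6-(2-methyl-1,3-dioxolan-2-yl)hex-2-enoate | COC(=O)/C([Cu])=C(\C)CCCC1(C)OCCO1 | intermediate
14 | methyl (2E)-3-methyl-6-(2-methyl-1,3-dioxolan-2-yl)hex-2-enoate | COC(=O)/C=C(\C)CCCC1(C)OCCO1 | intermediate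
15 | (2E)-3-methyl-6-(2-methyl-1,3-dioxolan-2-yl)hex-2-enoic acid | OC(=O)/C=C(\C)CCCC1(C)OCCO1 | intermediate
16 | (2S)-but-3-yn-2-ol | C[C@H](O)C#C | starting material
17 | dilithium salt: lithium (2S)-4-lithiobut-3-yn-2-olate | C[C@H](O[Li])C#C[Li] | intermediate
18 | (2S)-4-(tributylstannyl)but-3-yn-2-ol | C[C@H](O)C#C[Sn](CCCC)(CCCC)CCCC | intermediate
19 | zirconium intermediate: Cp2ZrCl alkoxide of (2S,3Z)-4-(tributylstannyl)-4-[chlorobis(cyclopentadienyl)zirconio]but-3-en-2-ol (Cp drawn σ-bonded) | C[C@H](O[Zr](Cl)(C1C=CC=C1)C1C=CC=C1)/C=C(\[Sn](CCCC)(CCCC)CCCC)[Zr](Cl)(C1C=CC=C1)C1C=CC=C1 | intermediate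
20 | (2S,3Z)-4-(tributylstannyl)but-3-en-2-ol | C[C@H](O)/C=C\[Sn](CCCC)(CCCC)CCCC | intermediate
21 | (2S,3Z)-4-(tributylstannyl)but-3-en-2-yl (2E)-3-methyl-6-(2-methyl-1,3-dioxolan-2-yl)hex-2-enoate | C[C@H](OC(=O)/C=C(\C)CCCC1(C)OCCO1)/C=C\[Sn](CCCC)(CCCC)CCCC | intermediate
22 | (2S,3Z,5E)-5-(5,5-dimethylfuran-2(5H)-ylidene)-6-oxohex-3-en-2-yl (2E)-3-methyl-6-(2-methyl-1,3-dioxolan-2-yl)hex-2-enoate | C[C@H](OC(=O)/C=C(\C)CCCC2(C)OCCO2)/C=C\C(C=O)=C1\C=CC(C)(C)O1 | intermediate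
23 | silyl ketene acetal: (1Z)-trimethylsilyl dienyl ketene acetal of 22 | C[C@H](O/C(O[Si](C)(C)C)=C/C(=C)CCCC2(C)OCCO2)/C=C\C(C=O)=C1\C=CC(C)(C)O1 | intermediate
24 | trimethylsilyl ester of 25 | C=C(CCCC2(C)OCCO2)[C@H](C(=O)O[Si](C)(C)C)[C@H](/C=C/C)/C(C=O)=C1/C=CC(C)(C)O1 | intermediate
25 | (2R,3S,4E)-3-[(1E)-1-(5,5-dimethylfuran-2(5H)-ylidene)-2-oxoethyl]-2-[5-(2-methyl-1,3-dioxolan-2-yl)pent-1-en-2-yl]hex-4-enoic acid | C=C(CCCC2(C)OCCO2)[C@H](C(=O)O)[C@H](/C=C/C)/C(C=O)=C1/C=CC(C)(C)O1 | intermediate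
26 | (2R,3S,4E)-3-[(1E)-1-(5,5-dimethylfuran-2(5H)-ylidene)-2-oxoethyl]-2-(6-oxohept-1-en-2-yl)hex-4-enoic acid | C=C(CCCC(C)=O)[C@H](C(=O)O)[C@H](/C=C/C)/C(C=O)=C1/C=CC(C)(C)O1 | intermediate
27 | 2-ethenyl-4,4,5,5-tetramethyl-1,3,2-dioxaborolane | C=CB1OC(C)(C)C(C)(C)O1 | starting material
28 | (2R,3S,4E)-3-[(1E)-1-(5,5-dimethylfuran-2(5H)-ylidene)-2-oxoethyl]-2-(6-oxohept-1-en-2-yl)-5-(4,4,5,5-tetramethyl-1,3,2-dioxaborolan-2-yl)pent-4-enoic acid | C=C(CCCC(C)=O)[C@H](C(=O)O)[C@H](/C=C/B2OC(C)(C)C(C)(C)O2)/C(C=O)=C1/C=CC(C)(C)O1 | intermediate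
29 | (2R,3S)-3-[(1E)-1-(5,5-dimethylfuran-2(5H)-ylidene)-2-oxoethyl]-5-oxo-2-(6-oxohept-1-en-2-yl)pentanoic acid | C=C(CCCC(C)=O)[C@H](C(=O)O)[C@H](CC=O)/C(C=O)=C1/C=CC(C)(C)O1 | target

## Step count, linear sequence and risks

Total step count: 14.
Longest linear sequence: 9 steps (steps 1, 2, 3, 4, 10, 11, 12, 13, 14). The other two branches are 8 steps each (5, 6, 9–14 and 7, 8, 9–14).

Steps most likely to fail:

Step 11 (Ireland–Claisen). The strong base must spare the free push-pull aldehyde. The (1Z) ketene acetal geometry, which decides the C2 configuration, is argued from the syn γ-deprotonation model and is not certain. The alkenyl group must also sit axial in a crowded chair. The fallback carries the formyl carbon as a Weinreb amide through the base step; it sets out from 3 and comes back at 25. Sonogashira coupling of 3 with N-methoxy-N-methylprop-2-ynamide (Pd(PPh3)2Cl2, CuI, Et3N) gives (4Z)-6-hydroxy-N-methoxy-N,6-dimethylhept-4-en-2-ynamide F1. The same DBU-catalysed 5-exo-dig oxa-Michael closure gives (2E)-2-(5,5-dimethylfuran-2(5H)-ylidene)-N-methoxy-N-methylacetamide F2. NIS then gives (2Z)-2-(5,5-dimethylfuran-2(5H)-ylidene)-2-iodo-N-methoxy-N-methylacetamide F3. Stille coupling with 21 (Pd2(dba)3, AsPh3, CuI) gives (2S,3Z,5E)-5-(5,5-dimethylfuran-2(5H)-ylidene)-6-[methoxy(methyl)amino]-6-oxohex-3-en-2-yl (2E)-3-methyl-6-(2-methyl-1,3-dioxolan-2-yl)hex-2-enoate F4. This amide has no base-sensitive formyl group, and LiN(iPr)2/TMSCl rearrangement gives (2R,3S,4E)-3-{(1E)-1-(5,5-dimethylfuran-2(5H)-ylidene)-2-[methoxy(methyl)amino]-2-oxoethyl}-2-[5-(2-methyl-1,3-dioxolan-2-yl)pent-1-en-2-yl]hex-4-enoic acid F5. Reduction of the Weinreb amide with iBu2AlH (THF, −78 °C, one extra equivalent for the carboxylic acid) returns aldehyde 25.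

Step 13 (cross-metathesis). The propenyl group sits next to a crowded allylic stereocentre and may react slowly with the bulky boronate partner. The fallback replaces the boron route by ethenolysis and a nitrite-modified Wacker oxidation; it sets out from 26 and comes back at 29. Ethenolysis (ethylene, 1 atm, the same ruthenium catalyst, CH2Cl2, 40 °C) gives (2R,3S)-3-[(1E)-1-(5,5-dimethylfuran-2(5H)-ylidene)-2-oxoethyl]-2-(6-oxohept-1-en-2-yl)pent-4-enoic acid F6. Aldehyde-selective Wacker oxidation of its monosubstituted vinyl group (PdCl2(PhCN)2, CuCl2, AgNO2, t-BuOH/MeNO2, O2, 25 °C; the 1,1-disubstituted alkene does not react) gives 29 directly.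

Step 10 (Stille coupling). The vinyl iodide is tetrasubstituted and hindered, and the stannane carries an allylic ester that zerovalent palladium could ionise. The fallback builds the same bond as an alkyne and then reduces it; it sets out from 15 and 16 and comes back at 22. DCC/DMAP esterification of 15 with 16 gives (2S)-but-3-yn-2-yl (2E)-3-methyl-6-(2-methyl-1,3-dioxolan-2-yl)hex-2-enoate F7. Sonogashira coupling with 8 (Pd(PPh3)2Cl2, CuI, Et3N, THF, 25 °C) gives (2S,5E)-5-(5,5-dimethylfuran-2(5H)-ylidene)-6-oxohex-3-yn-2-yl (2E)-3-methyl-6-(2-methyl-1,3-dioxolan-2-yl)hex-2-enoate F8. Cis-selective semi-reduction of the conjugated alkyne (Zn dust activated with Cu(OAc)2 and AgNO3, MeOH/H2O, 25 °C) gives 22.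

## Further compounds

F1 | step 11 | (4Z)-6-hydroxy-N-methoxy-N,6-dimethylhept-4-en-2-ynamide | CON(C)C(=O)C#C/C=C\C(C)(C)O
F2 | step 11 | (2E)-2-(5,5-dimethylfuran-2(5H)-ylidene)-N-methoxy-N-methylacetamide | CON(C)C(=O)/C=C1\C=CC(C)(C)O1
F3 | step 11 | (2Z)-2-(5,5-dimethylfuran-2(5H)-ylidene)-2-iodo-N-methoxy-N-methylacetamide | CON(C)C(=O)/C(I)=C1\C=CC(C)(C)O1
F4 | step 11 | (2S,3Z,5E)-5-(5,5-dimethylfuran-2(5H)-ylidene)-6-[methoxy(methyl)amino]-6-oxohex-3-en-2-yl (2E)-3-methyl-6-(2-methyl-1,3-dioxolan-2-yl)hex-2-enoate | C[C@H](OC(=O)/C=C(\C)CCCC2(C)OCCO2)/C=C\C(C(=O)N(C)OC)=C1\C=CC(C)(C)O1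
F5 | step 11 | (2R,3S,4E)-3-{(1E)-1-(5,5-dimethylfuran-2(5H)-ylidene)-2-[methoxy(methyl)amino]-2-oxoethyl}-2-[5-(2-methyl-1,3-dioxolan-2-yl)pent-1-en-2-yl]hex-4-enoic acid | C=C(CCCC2(C)OCCO2)[C@H](C(=O)O)[C@H](/C=C/C)/C(C(=O)N(C)OC)=C1/C=CC(C)(C)O1
F6 | step 13 | (2R,3S)-3-[(1E)-1-(5,5-dimethylfuran-2(5H)-ylidene)-2-oxoethyl]-2-(6-oxohept-1-en-2-yl)pent-4-enoic acid | C=C(CCCC(C)=O)[C@H](C(=O)O)[C@H](C=C)/C(C=O)=C1/C=CC(C)(C)O1
F7 | step 10 | (2S)-but-3-yn-2-yl (2E)-3-methyl-6-(2-methyl-1,3-dioxolan-2-yl)hex-2-enoate | C[C@H](OC(=O)/C=C(\C)CCCC1(C)OCCO1)C#C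
F8 | step 10 | (2S,5E)-5-(5,5-dimethylfuran-2(5H)-ylidene)-6-oxohex-3-yn-2-yl (2E)-3-methyl-6-(2-methyl-1,3-dioxolan-2-yl)hex-2-enoate | C[C@H](OC(=O)/C=C(\C)CCCC2(C)OCCO2)C#C/C(C=O)=C1/C=CC(C)(C)O1
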